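At early times the cedar run is slow, with 18.0% target at 0.250 min, which looks like precatalyst still turning into catalyst. Between 0.417 min and 0.667 min the readings give 0.544 mM/min, and the stretch before it gives 0.548 mM/min, so I take the first of these readings as a rough working rate of the cedar run, read while the catalyst may still be growing.

| flask | starting material | coupling partner | precatalyst | remark | time |
|---|---|---|---|---|---|
| cedar | 5.0 × 10⁻⁴ M | 0.55 mM | 75 µM | run made earlier |  |
| ash | 5.0 × 10⁻⁴ M | 0.37 mM | 75 µM | run made earlier |  |
| birch | 5.0 × 10⁻⁴ M | 0.83 mM | 75 µM | run made earlier |  |
| maple | 0.0010 M | 0.55 mM | 75 µM | run made earlier |  |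
| north-east | 5.0 × 10⁻⁴ M | 0.550 mM | 75 µM | everything together at the start | 3.0 min |
| north | 5.0 × 10⁻⁴ M | 0.550 mM (fed, over 80 s) | 75 µM | all else is in the flask from the start; the feed brings no volume worth counting | 3.0 min |
| west | 5.0 × 10⁻⁴ M (fed, over 80 s) | 0.550 mM | 75 µM | all else is in the flask from the start; the feed brings no volume worth counting | 3.0 min |
| north-west | 5.0 × 10⁻⁴ M | 0.550 mM (fed, over 8.0 s) | 75 µM | all else is in the flask from the start; the feed brings no volume worth counting | 3.0 min |

| run | time / min | target / % |
|---|---|---|
| cedar | 0.250 | 18.0 |
| cedar | 0.417 | 36.3 |
| cedar | 0.667 | 63.5 |
| cedar | 1.00 | 80.0 |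
| cedar | 2.00 | 88.2 |
| cedar | 3.00 | 91.8 |
| ash | 0.667 | 43.3 |
| ash | 1.33 | 61.9 |
| ash | 2.00 | 66.0 |
| ash | 2.50 | 65.1 |
| ash | 3.00 | 65.3 |
| ash | 4.00 | 65.7 |
| birch | 0.250 | 27.1 |
| birch | 0.667 | 78.8 |
| birch | 1.33 | 89.0 |
| birch | 2.00 | 87.9 |
| birch | 3.00 | 88.7 |
| birch | 4.00 | 87.6 |
| maple | 0.250 | 10.5 |
| maple | 0.500 | 26.1 |
| maple | 1.00 | 43.2 |
| maple | 2.00 | 44.4 |
| maple | 4.00 | 43.4 |

(scatter of a reading: 1 percentage point)

- what may be going on: starting material + coupling partner + catalyst -> target + catalyst; precatalyst -> catalyst; starting material + coupling partner -> uncatalysed product

1. the flask that comes out highest in amount of target, in percent of the starting material charged, or "all alike" when all lie within 1.5 percentage points (north-east / north / west / north-west / all alike)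
2. target at the end, in percent of the starting material charged, north-east
3. target at the end, in percent of the starting material charged, north
4. target at the end, in percent of the starting material charged, west
5. target at the end, in percent of the starting material charged, north-west

The plateaus show a loss. In maple the partner charged exceeds the target made by 0.116 mM, and in ash by 0.0415 mM. Ash has half the starting material of maple and loses a smaller share of its partner, 11.2% against 21.1%, so the split between target and uncatalysed product, the selectivity, seems to worsen as c(starting material) rises, though these two runs differ in partner as well.

Two of us disagree. The first chemist says the four flasks get the same charges and the same time, so each ends near the mean of the last two cedar readings, 90.0%, and they come out alike. The second says the order of addition matters, since it sets how much stands in the flask while the catalyst works.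

I side with the second. West's feed brings 0.375 mM/min, and set against the working rate this gives 0.689. This number, feed rate over working rate, is the dosing ratio. Below one, what enters can be used about as it arrives, so I treat the fast step as settled and expect a small stock; far above one, the feed is a batch. West lies below one, north is at 0.758, and north-west is far above one at 7.58. My order is west, then north, with north-west close to north-east.

The forecast names west, with 90.5% for north-east, 93% for north, 95.5% for west and 90.8% for north-west, on the ground that “Feeding starting material keeps its concentration low, suppressing the side reaction most”.

The flasks give 89.6% in north-east, 94.6% in north, 96.5% in west and 91.0% in north-west, so west is highest.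

    starting material + coupling partner + catalyst → target + catalyst, rate k1*[starting material]*[coupling partner]*[catalyst]/(1 + ([starting material]/sat1)) (0.210 mM, k = 1.10 × 10⁷ /M²/s)
    precatalyst → catalyst (k = 0.0150 /s)
    starting material + coupling partner → uncatalysed product (k = 8.80 /M/s)

West ran at a dosing ratio of 0.689, and at the end of its feed, 1.33 min, it held 16.6% of its starting material. Taking away the uncatalysed path cuts west's lead over north-east from 6.9 percentage points to −0.12 points, and taking away the wait for active catalyst leaves 1.1 points, so the two act together. North-west, at 7.58, still held 94.8% of its partner at 0.133 min, and there the first chemist's view holds: it ended 1.4 points above north-east, inside the 1.5 points margin.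

The data are calculated with made-up constants.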